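## Structural features

The target is a flavone: a 4H-chromen-4-one (benzo ring A fused to the 4-pyranone ring C) that carries the phenyl ring B on C2 through the C2–C1' bond. Ring A has the 5,7-dihydroxy pattern, with the 5-OH hydrogen-bonded to the C4 carbonyl. Ring B is pentasubstituted: four contiguous oxygens on C2'–C5' (OMe, OH, OMe, OMe) and a single hydrogen at C6'. There is no stereocentre; the only stereochemical element met on the way is the geometry of an enol-ether double bond in the intermediates. Fragile points are the three free phenols (ring B is easily oxidized once deprotonated), the aryl methyl ethers under strongly Lewis-acidic or nucleophilic acid conditions, and the C3–H/C4=O unit under base. Rings A and C are routine. The real difficulty is ring B, where the one free hydroxyl sits at C3' between two methoxy groups; selective demethylation or selective protection of a tetraoxygenated benzene would not deliver this reliably. The key step exploits exactly this: C3' is made from the carbonyl carbon of a four-membered ring, so its oxygen never carries a methyl group, while C4' and C5' come from the two methoxy-bearing ring carbons and C2' from a methoxy-bearing vinyl carbon.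

## Logic of the disconnections

**18 back to 16.** The O1–C2 bond of ring C is cut (retro-cyclodehydration), together with the O–Si bond on the 3'-oxygen. Ring C is only the dehydrated form of an o-hydroxyaryl 1,3-diketone, and the acid that closes it also removes a silyl ether, so the last protecting group costs no separate step. One ring disappears and an open chain between two arenes remains. The forward step must dehydrate without cleaving aryl methyl ethers. Ring A of 16 is symmetric, so no regiochemical question arises; 17 is the presumed transient.

**16 back to 13 and 14.** The C2–C3 bond (flavone numbering) is cut, between the methylene carbon and the ring B carbonyl. This is the convergent point: ring A with C3 and C4 is commercial 14, and ring B with C2 arrives as an acyl chloride. Ring A then needs neither construction nor protection. The forward step must acylate carbon in the presence of three free phenols, so 14 is used as its polyanion 15 and 13 carries a silyl ether.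

**13 back to 10 (through 12 and 11).** No skeletal bond is cut; a C–Cl bond, two Si–O bonds and the ester O–CH3 bond are traced back. The acyl chloride needs the phenol masked, a silyl ester converts into an acyl chloride under neutral conditions, and the acid comes from the methyl ester. This arrives at 10, the direct product of the ring-forming step. The demand is hydrolysis of a hindered, electron-rich ester with exclusion of air.

**10 back to 7 (through 9 and 8).** The C2'–C3' bond is cut (retro-6π) and C3' is reconnected to C6' (retro-4π), which folds C3'–C4'–C5'–C6' into a four-membered ring. The cut is made here because the carbonyl carbon of that ring then encodes the single free hydroxyl. A benzene with four differentiated oxygens becomes a cyclobutenone joined to an enol-ether ester, with no protecting group on ring B. The forward step must pass through the inward-rotated ketene although outward rotation is preferred; reversibility of the opening has to supply it. 7 must be handled below its opening temperature.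

**7 back to 3 and 6.** The bond between the sp3 ring carbon and the ester α-carbon (future C6'–C1') is cut. It is an allylic, α-keto sp3–sp2 bond, suited to palladium-catalysed coupling of a chloride with an alkenyl metal. It separates a four-carbon ring fragment from a three-carbon ester fragment, each one or two steps from commerce. The coupling must occur at the hydrogen-bearing allyl terminus, retain alkene geometry, and run below the temperature at which 7 opens.

**3 back to 1 (through 2).** The C–Cl bond is traced to C–OH and the C–H bond to a carbonyl. This reaches symmetric, commercial 1. The forward steps need mono-reduction of one of two equivalent carbonyls and a chlorination that avoids acid, because 2 ionizes and loses a methyl group under acid.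

**6 back to 4 (through 5).** The C–Sn bond is traced to the vinylic C–H bond α to the ester. That hydrogen is the kinetically acidic one, and 4 is commercial. The forward step needs low temperature so that 5 keeps its geometry and does not eliminate methoxide.

## Other disconnections considered

**Alternative 1:** The cut removes O1–C8a, C4–C4a and O1–C2 at once. Ring A arrives as an aryne and ring B with C2–C4 as 3-[3-(benzyloxy)-2,4,5-trimethoxyphenyl]propiolic acid A3.
- **Forward step:** Fluoride would release the aryne from 3,5-bis(benzyloxy)-2-(trimethylsilyl)phenyl trifluoromethanesulfonate A2. The carboxylate of A3 adds to the aryne carbon remote from the flanking benzyloxy group, the aryl anion attacks the acyl carbon (net C–O insertion), and the phenoxide closes ring C by 6-endo addition to the ynone. This gives 5,7,3'-tris(benzyloxy)-2',4',5'-trimethoxyflavone A1; hydrogenolysis would then give 18.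
- **In favour:** Three bonds and ring C form in one operation. On convergence of the fragment union it is better than the chosen route, which needs steps 9 and 10 for the same union. The flanking alkoxy group steers aryne capture in the right sense.
- **Against:** It does nothing for ring B. A3 already contains the full oxygen pattern with the 3'-oxygen differentiated, so the real problem is only moved into the preparation of A3. A2 needs several steps of its own. The aryl anion can be protonated before acyl transfer, arylpropiolates tend to decarboxylate under basic fluoride conditions, and three benzyl ethers must be removed at the end.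
- **Comparison:** It equals the chosen plan for rings A and C and is weaker for ring B. Mechanistically it is a polar cascade with several exits, against a unimolecular pericyclic cascade with one productive exit. The step count would be similar or longer once A2 and A3 are included.

**Alternative 2:** Ring A is built last on a preformed pyranone carrying ring B. The bonds C8–C8a, C5–C6, C7–C8 and C4a–C5 are traced back to 2-(diazoacetyl)-6-[3-(benzyloxy)-2,4,5-trimethoxyphenyl]-4H-pyran-4-one A5 and (triisopropylsilyloxy)acetylene A6.
- **Forward step (Danheiser benzannulation):** Photochemical Wolff rearrangement of A5 forms C8–C8a by 1,2-shift and gives a vinylketene. [2+2] cycloaddition with A6 forms C5–C6 and C7–C8. Heating drives 4π opening and 6π closure (C4a–C5) to 3'-(benzyloxy)-5-hydroxy-2',4',5'-trimethoxy-7-(triisopropylsilyloxy)flavone A4; desilylation and hydrogenolysis would give 18.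
- **In favour:** The pericyclic logic is the same as in the chosen key step, so the two are equal in mechanistic reliability of the ring-forming cascade. Regiochemistry is fixed by connectivity. The 5- and 7-oxygens emerge differentiated, which would be better than the chosen route if a 7-O-substituted analogue were wanted.
- **Against:** Both ring A hydroxyls are free in this target, so the differentiation buys nothing, and ring A can be bought intact as 14. Ring B must still be made separately with a protected 3'-oxygen. A5 needs a pyranone carboxylic acid precursor and diazoketone chemistry, A6 is a multi-step reagent, and the pyranone chromophore may compete for light in the Wolff step. Two deprotections follow.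
- **Comparison:** Equal in mechanistic type, better in regiochemical information for ring A, clearly worse in step economy and in where the effort is spent.

**Alternative 3:** The cut is the single bond C4a–C5. Ring A is unrolled into a 3-oxobutanoate chain on the pyranone, methyl 4-{6-[3-(benzyloxy)-2,4,5-trimethoxyphenyl]-4-oxo-4H-pyran-2-yl}-3-oxobutanoate A8.
- **Forward step:** A methoxide base would generate the vinylogous enolate running from the side-chain methylene through C8a to C4a. Attack of C4a on the ester carbonyl (Claisen-type, six-membered) and enolization aromatize ring A to 3'-(benzyloxy)-5,7-dihydroxy-2',4',5'-trimethoxyflavone A7; hydrogenolysis would give 18.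
- **In favour:** A biomimetic, metal-free closure driven by aromatization. Ring A appears with both hydroxyls free and correctly placed, which equals the chosen route, and only one protecting group is removed at the end, as in the chosen route.
- **Against:** The most acidic position of A8 is the methylene between ketone and ester, not the one whose deprotonation makes C4a nucleophilic. A polyanion is therefore needed, and O-acylation and other condensation modes compete. Alkoxide can open the pyranone. A8 must be assembled by lateral acylation of a methylpyranone with its own regiochemical questions, and the ring B problem is again presupposed solved.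
- **Comparison:** Equal to the chosen plan in protecting-group economy on ring A, less secure mechanistically, and probably longer because A8 and its ring B building block both need multi-step preparation.

Key step: step 5

**Remarks on the chemistry**

- Assumption: "safe" is read as low chemical risk. Compounds 2, 3, 7 and 9 are racemic; their single stereocentre is erased in step 5, so no stereocontrol is attempted.
- Structure check: 7 and 10 were re-derived atom by atom and need no correction. The descriptors change E (4), Z (6), E (7) through CIP priorities only; the methoxy group stays trans to the ester throughout.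
- Design choices: the precursor 7 itself is kept as the methyl ester with E geometry. The chloride is made without acid. The coupling is copper-assisted and held at or below 40 °C so that 7 is obtained before the cascade. The end-game uses unprotected 14, with no benzyl ethers and no hydrogenolysis.

## Route

Step 1
Reactants: 1 dimethyl squarate (3,4-dimethoxycyclobut-3-ene-1,2-dione)
Product: 2 4-hydroxy-2,3-dimethoxycyclobut-2-en-1-one (racemic)
Conditions: LiAlH(OtBu)3 (1.1 equiv), THF, −78 → −20 °C; aq. potassium sodium tartrate (pH 7), 0 °C
Reagents that add atoms: none
Why: Hydride 1,2-reduction of one of two equivalent carbonyls; the product is a vinylogous ester whose remaining carbonyl is less electrophilic than those of 1, so a bulky hydride at low temperature should stop at mono-reduction. The new stereocentre is formed racemic, and the neutral work-up avoids acid-induced ionization of the hydroxyl.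

Step 2
Reactants: 2 4-hydroxy-2,3-dimethoxycyclobut-2-en-1-one
Product: 3 4-chloro-2,3-dimethoxycyclobut-2-en-1-one (racemic)
Conditions: 1-chloro-N,N,2-trimethylprop-1-en-1-amine (1.1 equiv), CH2Cl2, −20 → 0 °C; concentrate cold, use at once
Reagents that add atoms: 1-chloro-N,N,2-trimethylprop-1-en-1-amine, SMILES CC(C)=C(Cl)N(C)C
Why: Deoxychlorination under neutral conditions via an alkoxyiminium chloride; chloride should displace at the α-keto carbon, where SN2 is accelerated, and the only by-product is a neutral amide, so no acid is present to trigger rearrangement of the dimethoxycyclobutenone. The chloride is not stored, because its C–Cl bond ionizes readily.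

Step 3
Reactants: 4 methyl (E)-3-methoxyacrylate
Product: 6 methyl (Z)-3-methoxy-2-(tributylstannyl)acrylate, via α-lithioacrylate 5 (not isolated)
Conditions: LiN(iPr)2 (1.05 equiv), THF, −90 °C, 20 min; Bu3SnCl (1.1 equiv), −90 → −40 °C
Reagents that add atoms: tributyltin chloride, SMILES CCCC[Sn](Cl)(CCCC)CCCC
Why: Kinetic vinylic deprotonation α to the ester of a β-alkoxyacrylate, then stannylation with retention; the vinyllithium is configurationally stable at this temperature, so tin ends up cis to the methoxy group. The change of descriptor from E to Z is a priority effect only.

Step 4
Reactants: 3 4-chloro-2,3-dimethoxycyclobut-2-en-1-one; 6 methyl (Z)-3-methoxy-2-(tributylstannyl)acrylate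
Product: 7 methyl (E)-2-(2,3-dimethoxy-4-oxocyclobut-2-en-1-yl)-3-methoxyacrylate (racemic)
Conditions: Pd2(dba)3 (2.5 mol %), tri(2-furyl)phosphine (10 mol %), CuI (10 mol %), THF–NMP (4:1), 25 → 40 °C, dark; filtration through KF on silica, cold chromatography on neutral alumina
Reagents that add atoms: none
Why: Stille coupling of a 4-chlorocyclobutenone: zerovalent palladium inserts into the allylic, α-keto C–Cl bond to give a divalent palladium η3-oxocyclobutenyl chloride, CuI (monovalent copper) relays the hindered alkenyl group from tin, and reductive elimination at the hydrogen-bearing terminus keeps the vinylogous ester intact. Alkene geometry is retained and the sp3 centre is racemic; the temperature stays at or below 40 °C so that 7 does not yet open, and any 10 formed early is simply carried forward.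

Step 5
Reactants: 7 methyl (E)-2-(2,3-dimethoxy-4-oxocyclobut-2-en-1-yl)-3-methoxyacrylate
Product: 10 methyl 3-hydroxy-2,4,5-trimethoxybenzoate, via inward-rotated dienylketene 8 (not isolated), via cyclohexa-2,4-dienone tautomer 9 (not isolated)
Conditions: PhMe (0.02 M, degassed), 110 °C, Ar
Reagents that add atoms: none
Why: Heating cleaves the C(=O)–C(sp3) bond of 7 in a conrotatory 4π electrocyclic opening; outward rotation of the alkenyl group is kinetically preferred but gives a ketene geometry that can only re-close to 7, whereas inward rotation gives 8, in which the ketene carbon lies next to the methoxy-bearing vinyl carbon. 8 then undergoes a disrotatory 6π electrocyclization (all-carbon six-membered ring, ketene carbon onto the vinyl terminus, forming the future C2'–C3' bond) to the dienone 9, and enolization of 9 (transfer of the C2' hydrogen to the carbonyl oxygen) should give the phenol 10 irreversibly, which drains the reversible opening. The closest known reaction type is the thermal benzannulation of 4-alkenyl- and 4-arylcyclobutenones to phenols, including cyclobutenones made by palladium-catalysed coupling of 4-chlorocyclobutenones. No stereocentre is created: the sp3 centre of 7 becomes the C6'–H carbon of the arene and the sp3 carbon of 9 is lost on aromatization. The step needs regioselective closure, which is structural (the only six-membered closure open to the ketene carbon is onto the enol-ether carbon; the ester carbonyl would require a seven-membered ring), and preference for intramolecular closure over intermolecular ketene capture, which high dilution in an aprotic solvent should secure. The oxygen pattern follows from connectivity alone: the two ring methoxy carbons become C4' and C5', the enol-ether carbon becomes C2'–OMe, and the former carbonyl is the only unmethylated oxygen, C3'–OH.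

Step 6
Reactants: 10 methyl 3-hydroxy-2,4,5-trimethoxybenzoate
Product: 11 3-hydroxy-2,4,5-trimethoxybenzoic acid
Conditions: LiOH·H2O (4 equiv), THF–MeOH–H2O (2:1:1), 50 °C, Ar; then 1 M HCl to pH 2
Reagents that add atoms: lithium hydroxide monohydrate (hydroxide oxygen), SMILES [Li+].[OH-].O
Why: Saponification of an ortho-substituted, electron-rich methyl ester needs mild heating; argon protects the electron-rich phenoxide from air oxidation, and gentle acidification avoids protodecarboxylation.

Step 7
Reactants: 11 3-hydroxy-2,4,5-trimethoxybenzoic acid
Product: 12 tert-butyldimethylsilyl 3-(tert-butyldimethylsilyloxy)-2,4,5-trimethoxybenzoate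
Conditions: TBSCl (2.5 equiv), imidazole (5 equiv), DMF, 25 °C
Reagents that add atoms: tert-butyldimethylsilyl chloride, SMILES CC(C)(C)[Si](C)(C)Cl
Why: Imidazole-promoted silylation of both the phenol and the acid; the silyl ether survives the strong base of step 9 and is acid-labile, and the silyl ester is the direct precursor of the acyl chloride.

Step 8
Reactants: 12 tert-butyldimethylsilyl 3-(tert-butyldimethylsilyloxy)-2,4,5-trimethoxybenzoate
Product: 13 3-(tert-butyldimethylsilyloxy)-2,4,5-trimethoxybenzoyl chloride
Conditions: (COCl)2 (1.5 equiv), DMF (cat.), CH2Cl2, 0 °C → rt; evaporate, use crude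
Reagents that add atoms: oxalyl chloride, SMILES O=C(Cl)C(=O)Cl
Why: Vilsmeier-type conversion of a silyl ester into the acyl chloride; no hydrogen chloride is liberated (the silicon leaves as silyl chloride), so the aryl silyl ether should stay in place.

Step 9
Reactants: 14 2,4,6-trihydroxyacetophenone; 13 3-(tert-butyldimethylsilyloxy)-2,4,5-trimethoxybenzoyl chloride
Product: 16 1-[3-(tert-butyldimethylsilyloxy)-2,4,5-trimethoxyphenyl]-3-(2,4,6-trihydroxyphenyl)propane-1,3-dione, via tetralithium enolate triphenoxide 15 (not isolated)
Conditions: 14 (dried), LiN(SiMe3)2 (4.3 equiv), THF, −78 → −10 °C; then 13 in THF, −78 °C → rt; aq. NH4Cl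
Reagents that add atoms: none
Why: Claisen-type C-acylation of a ketone enolate: in the tetra-anion the enolate carbon is the most nucleophilic site, while the three phenoxides are charge-delocalized and hindered, so the β-diketone should form directly without protecting ring A. The excess base keeps the product deprotonated and prevents a second acylation.

Step 10
Reactants: 16 1-[3-(tert-butyldimethylsilyloxy)-2,4,5-trimethoxyphenyl]-3-(2,4,6-trihydroxyphenyl)propane-1,3-dione
Product: 18 5,7,3'-trihydroxy-2',4',5'-trimethoxyflavone (target), via 3'-O-silyl flavone 17 (not isolated)
Conditions: AcOH, H2SO4 (0.5 vol %), 95 °C; pour into water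
Reagents that add atoms: none
Why: Acid-catalysed cyclodehydration of an o-hydroxyaryl β-diketone (addition of an ortho hydroxyl to the ring B carbonyl, then loss of water, closing ring C), with acidolysis of the aryl silyl ether in the same pot. Ring A is symmetric, so either ortho hydroxyl gives the same flavone, and the methyl ethers should survive because no nucleophilic halide is present.

## Compound list

1 | dimethyl squarate (3,4-dimethoxycyclobut-3-ene-1,2-dione) | COC1=C(OC)C(=O)C1=O | starting material
2 | 4-hydroxy-2,3-dimethoxycyclobut-2-en-1-one (racemic) | O=C1C(OC)=C(OC)C1O | intermediate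
3 | 4-chloro-2,3-dimethoxycyclobut-2-en-1-one (racemic) | O=C1C(OC)=C(OC)C1Cl | intermediate
4 | methyl (E)-3-methoxyacrylate | CO/C=C/C(=O)OC | starting material
5 | methyl (E)-2-lithio-3-methoxyacrylate (lithium cis to the methoxy group; not isolated) | CO/C=C(/C(=O)OC)[Li] | intermediate
6 | methyl (Z)-3-methoxy-2-(tributylstannyl)acrylate | CO/C=C(/C(=O)OC)[Sn](CCCC)(CCCC)CCCC | intermediate
7 | methyl (E)-2-(2,3-dimethoxy-4-oxocyclobut-2-en-1-yl)-3-methoxyacrylate (racemic) | O=C1C(OC)=C(OC)C1/C(C(=O)OC)=C\OC | intermediate
8 | methyl (E)-2-[(1E)-2,3-dimethoxy-4-oxobuta-1,3-dien-1-yl]-3-methoxyacrylate (dienylketene, ketene carbon cis to the acrylate; not isolated) | O=C=C(OC)/C(OC)=C\C(C(=O)OC)=C/OC | intermediate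
9 | methyl 3,4,6-trimethoxy-5-oxocyclohexa-1,3-diene-1-carboxylate (racemic; not isolated) | COC(=O)C1=CC(OC)=C(OC)C(=O)C1OC | intermediate
10 | methyl 3-hydroxy-2,4,5-trimethoxybenzoate | COC(=O)c1cc(OC)c(OC)c(O)c1OC | intermediate
11 | 3-hydroxy-2,4,5-trimethoxybenzoic acid | COc1cc(C(=O)O)c(OC)c(O)c1OC | intermediate
12 | tert-butyldimethylsilyl 3-(tert-butyldimethylsilyloxy)-2,4,5-trimethoxybenzoate | COc1cc(C(=O)O[Si](C)(C)C(C)(C)C)c(OC)c(O[Si](C)(C)C(C)(C)C)c1OC | intermediate
13 | 3-(tert-butyldimethylsilyloxy)-2,4,5-trimethoxybenzoyl chloride | COc1cc(C(=O)Cl)c(OC)c(O[Si](C)(C)C(C)(C)C)c1OC | intermediate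
14 | 2,4,6-trihydroxyacetophenone | CC(=O)c1c(O)cc(O)cc1O | starting material
15 | tetralithium enolate triphenoxide of 2,4,6-trihydroxyacetophenone (not isolated) | [Li+].[Li+].[Li+].[Li+].C=C([O-])c1c([O-])cc([O-])cc1[O-] | intermediate
16 | 1-[3-(tert-butyldimethylsilyloxy)-2,4,5-trimethoxyphenyl]-3-(2,4,6-trihydroxyphenyl)propane-1,3-dione | COc1cc(C(=O)CC(=O)c2c(O)cc(O)cc2O)c(OC)c(O[Si](C)(C)C(C)(C)C)c1OC | intermediate
17 | 3'-(tert-butyldimethylsilyloxy)-5,7-dihydroxy-2',4',5'-trimethoxyflavone (not isolated) | COc1cc(-c2cc(=O)c3c(O)cc(O)cc3o2)c(OC)c(O[Si](C)(C)C(C)(C)C)c1OC | intermediate
18 | 5,7,3'-trihydroxy-2',4',5'-trimethoxyflavone | COc1cc(-c2cc(=O)c3c(O)cc(O)cc3o2)c(OC)c(O)c1OC | target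

## Step count and least certain steps

Total step count: 10. Longest linear sequence: 9 steps (steps 1, 2, 4, 5, 6, 7, 8, 9, 10, from 1 to 18); step 3 is a one-step side branch.

**Step 5 (key step).**
- Risk: intermolecular consumption of the ketene (acylation of the phenol as it forms, or dimerization). The productive inward rotation is the disfavoured mode and the closure is onto a terminus with an inward methoxy group, so the substrate may spend a long time cycling through unproductive openings.
- Fallback: put a hydroxyl on the sp3 carbon so that the intrinsic torquoselectivity turns the alkenyl group inward, then remove the extra oxygen. It sets out from 1 and 5 (5 generated from 4 as in step 3) and returns at 11. Addition of 5 to one carbonyl of 1 (THF, −90 °C, NH4Cl quench) should give the tertiary alcohol methyl (E)-2-(1-hydroxy-2,3-dimethoxy-4-oxocyclobut-2-en-1-yl)-3-methoxyacrylate F1. Heating F1 in toluene (Moore rearrangement; the hydroxyl rotates outward) should give the hydroquinone methyl 3,6-dihydroxy-2,4,5-trimethoxybenzoate F2, kept under argon. Silylation of the non-chelated hydroxyl (TBSCl, imidazole) gives methyl 3-(tert-butyldimethylsilyloxy)-6-hydroxy-2,4,5-trimethoxybenzoate F3. Triflation of the remaining ester-chelated hydroxyl (Tf2O, pyridine) gives methyl 3-(tert-butyldimethylsilyloxy)-2,4,5-trimethoxy-6-(trifluoromethylsulfonyloxy)benzoate F4. Reduction of the aryl triflate (Pd(OAc)2, 1,3-bis(diphenylphosphino)propane, Et3SiH, DMF, 60 °C) gives methyl 3-(tert-butyldimethylsilyloxy)-2,4,5-trimethoxybenzoate F5. Aqueous LiOH then cleaves ester and silyl ether to 11. This detour also bypasses steps 1, 2 and 4 and is no longer than the sequence it replaces.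

**Step 2.**
- Risk: ionization of the new C–Cl bond (the cation is stabilized by the C2 methoxy group), return of chloride at the methoxy-bearing terminus and irreversible loss of chloromethane, during the reaction or on handling.
- Fallback: change the leaving group and the activation mode; it sets out from 2 and returns at 7. Acetylation of 2 (Ac2O, pyridine, cat. DMAP, 0 °C) should give 2,3-dimethoxy-4-oxocyclobut-2-en-1-yl acetate F6, whose leaving group cannot demethylate. F6 is then ionized by zerovalent palladium and coupled with 6 in the allylic-acetate variant of the Stille coupling (Pd2(dba)3, tri(2-furyl)phosphine, LiCl, CuI, DMF, 25 → 40 °C) to give 7.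

**Step 4.**
- Risk: slow transfer of the hindered, electron-poor alkenyl group from tin, so that decomposition of 3, cine substitution or premature ring opening outruns coupling. A lesser concern is reductive elimination at the methoxy-bearing allyl terminus.
- Fallback: change the organometallic partner; it sets out from 4 (through 5) and 3 and returns at 7. Transmetalation of 5 with ZnCl2 (−90 → −40 °C) should give methyl (Z)-2-(chlorozincio)-3-methoxyacrylate F7, which is coupled with 3 in a Negishi coupling (Pd2(dba)3, tri(2-furyl)phosphine, THF, 0 → 25 °C). Zinc transfers much faster than tin, so the coupling can be run cold.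

**Step 3.**
- Risk: β-elimination of lithium methoxide from 5, and attack of 5 on the ester of unreacted 4, if the temperature drifts upward.
- Fallback: replace deprotonation by halogenation and halogen–metal exchange; it sets out from 4 and returns at 6. Iodination by addition–elimination (N-iodosuccinimide, AcOH, CH2Cl2; then Et3N) should give methyl (Z)-2-iodo-3-methoxyacrylate F8. Iodine–magnesium exchange (iPrMgCl·LiCl, THF, −40 °C) gives methyl (Z)-2-(chloromagnesio)-3-methoxyacrylate F9, which is quenched with Bu3SnCl to give 6.

## Further compounds

F1 | step 5 | methyl (E)-2-(1-hydroxy-2,3-dimethoxy-4-oxocyclobut-2-en-1-yl)-3-methoxyacrylate (racemic) | O=C1C(OC)=C(OC)C1(O)/C(C(=O)OC)=C\OC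
F2 | step 5 | methyl 3,6-dihydroxy-2,4,5-trimethoxybenzoate | COC(=O)c1c(O)c(OC)c(OC)c(O)c1OC
F3 | step 5 | methyl 3-(tert-butyldimethylsilyloxy)-6-hydroxy-2,4,5-trimethoxybenzoate | COC(=O)c1c(O)c(OC)c(OC)c(O[Si](C)(C)C(C)(C)C)c1OC
F4 | step 5 | methyl 3-(tert-butyldimethylsilyloxy)-2,4,5-trimethoxy-6-(trifluoromethylsulfonyloxy)benzoate | COC(=O)c1c(OS(=O)(=O)C(F)(F)F)c(OC)c(OC)c(O[Si](C)(C)C(C)(C)C)c1OC
F5 | step 5 | methyl 3-(tert-butyldimethylsilyloxy)-2,4,5-trimethoxybenzoate | COC(=O)c1cc(OC)c(OC)c(O[Si](C)(C)C(C)(C)C)c1OC
F6 | step 2 | 2,3-dimethoxy-4-oxocyclobut-2-en-1-yl acetate (racemic) | CC(=O)OC1C(=O)C(OC)=C1OC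
F7 | step 4 | methyl (Z)-2-(chlorozincio)-3-methoxyacrylate | CO/C=C(/C(=O)OC)[Zn]Cl
F8 | step 3 | methyl (Z)-2-iodo-3-methoxyacrylate | CO/C=C(/C(=O)OC)I
F9 | step 3 | methyl (Z)-2-(chloromagnesio)-3-methoxyacrylate | CO/C=C(/C(=O)OC)[Mg]Cl
A1 | alternative 1 | 5,7,3'-tris(benzyloxy)-2',4',5'-trimethoxyflavone | COc1cc(-c2cc(=O)c3c(OCc4ccccc4)cc(OCc4ccccc4)cc3o2)c(OC)c(OCc2ccccc2)c1OC
A2 | alternative 1 | 3,5-bis(benzyloxy)-2-(trimethylsilyl)phenyl trifluoromethanesulfonate | C[Si](C)(C)c1c(OCc2ccccc2)cc(OCc2ccccc2)cc1OS(=O)(=O)C(F)(F)F
A3 | alternative 1 | 3-[3-(benzyloxy)-2,4,5-trimethoxyphenyl]propiolic acid | COc1cc(C#CC(=O)O)c(OC)c(OCc2ccccc2)c1OC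
A4 | alternative 2 | 3'-(benzyloxy)-5-hydroxy-2',4',5'-trimethoxy-7-(triisopropylsilyloxy)flavone | COc1cc(-c2cc(=O)c3c(O)cc(O[Si](C(C)C)(C(C)C)C(C)C)cc3o2)c(OC)c(OCc2ccccc2)c1OC
A5 | alternative 2 | 2-(diazoacetyl)-6-[3-(benzyloxy)-2,4,5-trimethoxyphenyl]-4H-pyran-4-one | COc1cc(-c2cc(=O)cc(C(=O)C=[N+]=[N-])o2)c(OC)c(OCc2ccccc2)c1OC
A6 | alternative 2 | (triisopropylsilyloxy)acetylene | C#CO[Si](C(C)C)(C(C)C)C(C)C
A7 | alternative 3 | 3'-(benzyloxy)-5,7-dihydroxy-2',4',5'-trimethoxyflavone | COc1cc(-c2cc(=O)c3c(O)cc(O)cc3o2)c(OC)c(OCc2ccccc2)c1OC
A8 | alternative 3 | methyl 4-{6-[3-(benzyloxy)-2,4,5-trimethoxyphenyl]-4-oxo-4H-pyran-2-yl}-3-oxobutanoate | COC(=O)CC(=O)Cc1cc(=O)cc(-c2cc(OC)c(OC)c(OCc3ccccc3)c2OC)o1
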